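## Retrosynthetic overview

1. The target is epiafzelechin-(4β→8)-epiafzelechin-(4β→8)-4'-O-methylepigallocatechin. The last step is hydrogenolysis of thirteen benzyl ethers.
2. Each epiafzelechin C ring is cut at O1–C8a and C3–C4. This leaves a diarylcarbenium ion and one chiral C2–C3 piece, hydroxy acid 19, made by an Evans glycolate aldol.
3. Enabling feature: C4 of the middle unit is a methine between two phloroglucinol-type rings (ring A of the middle unit and C8 of ring A of the bottom unit). As a cation it is persistent and coloured. Its charge reaches the ortho carbon C8a, so C4 and C8a form a 1,3-bis-electrophile. O1 (alcohol) and C3 (radical after loss of CO2) answer it.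
4. The cations come from 8-lithio flavans and fluoro aldehyde 9. The bottom unit comes from (−)-epigallocatechin.
5. Ring order: bottom C ring (present in 1), then middle C ring (step 11), then top C ring (step 14).

Key step: step 11

Assumption: the SMILES is read as (2R,3R), 2,3-cis, in all three flavan units, with both interflavan bonds 3,4-trans (4β→8). Flavan numbering (O1, C2–C4, C4a, C5–C8, C8a) is used throughout.

## Route

**Step 1**
Reactants: 1 (−)-epigallocatechin
Product: 2 4'-O-methyl-(−)-epigallocatechin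
Conditions: MeI (1.0 equiv), K2CO3 (1.0 equiv), acetone, Ar, 23 °C
Reagents that add atoms: iodomethane, CI
Why: The central 4'-OH of the pyrogallol ring is the most acidic phenol because two hydrogen-bond donors flank its phenoxide, so a Williamson methylation with one equivalent of weak base should go mainly to O4' and touches no stereocentre.

**Step 2**
Reactants: 2 4'-O-methyl-(−)-epigallocatechin
Product: 3 5,7,3',5'-tetra-O-benzyl-4'-O-methyl-(−)-epigallocatechin (3-OH free)
Conditions: BnBr (4.4 equiv), K2CO3, DMF, Ar, 23 °C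
Reagents that add atoms: benzyl bromide, BrCc1ccccc1
Why: Williamson etherification of the four remaining phenols, since K2CO3 does not deprotonate the secondary 3-OH and mild base under argon should leave C2 unchanged.

**Step 3**
Reactants: 3 5,7,3',5'-tetra-O-benzyl-4'-O-methyl-(−)-epigallocatechin
Product: 4 3,5,7,3',5'-penta-O-benzyl-4'-O-methyl-(−)-epigallocatechin
Conditions: NaH, BnBr, DMF, 0 → 23 °C
Reagents that add atoms: benzyl bromide, BrCc1ccccc1
Why: Williamson etherification of the secondary alcohol at oxygen only, so C3 keeps its configuration and the later organolithium and cation steps meet no free OH.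

**Step 4**
Reactants: 4 3,5,7,3',5'-penta-O-benzyl-4'-O-methyl-(−)-epigallocatechin
Product: 5 8-bromo-3,5,7,3',5'-penta-O-benzyl-4'-O-methyl-(−)-epigallocatechin
Conditions: NBS (1.0 equiv), CH2Cl2, −78 → 0 °C, dark
Reagents that add atoms: N-bromosuccinimide, O=C1CCC(=O)N1Br
Why: Electrophilic aromatic bromination of the most electron-rich ring, where C8 (next to the ring oxygen) is more accessible than C6 (between two benzyloxy groups), as is general for 5,7-di-O-benzyl flavans.

**Step 5**
Reactants: 6 5-fluororesorcinol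
Product: 7 1,3-bis(benzyloxy)-5-fluorobenzene
Conditions: BnBr (2.2 equiv), K2CO3, DMF, 60 °C
Reagents that add atoms: benzyl bromide, BrCc1ccccc1
Why: Plain Williamson etherification of both phenols, with the C–F bond inert under these conditions.

**Step 6**
Reactants: 7 1,3-bis(benzyloxy)-5-fluorobenzene
Product: 9 2,4-bis(benzyloxy)-6-fluorobenzaldehyde, via aryl iminium salt 8 (not isolated)
Conditions: POCl3, DMF, 0 → 60 °C; then H2O
Reagents that add atoms: N,N-dimethylformamide, CN(C)C=O; water, O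
Why: Vilsmeier–Haack formylation should prefer the two equivalent positions para to one benzyloxy group and next to the small fluorine over the crowded position between the two benzyloxy groups.

**Step 7**
Reactants: 10 (S)-4-benzyloxazolidin-2-one; 11 benzyloxyacetyl chloride
Product: 13 (S)-4-benzyl-3-(benzyloxyacetyl)oxazolidin-2-one, via N-lithio oxazolidinone 12 (not isolated)
Conditions: n-BuLi, THF, −78 °C; then 11, −78 → 0 °C
Reagents that add atoms: none
Why: Standard N-acylation of the lithiated Evans auxiliary with an acid chloride, which leaves the auxiliary stereocentre untouched.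

**Step 8**
Reactants: 13 (S)-4-benzyl-3-(benzyloxyacetyl)oxazolidin-2-one; 14 4-(benzyloxy)benzaldehyde
Product: 17 (S)-4-benzyl-3-{(2S,3R)-2-(benzyloxy)-3-[4-(benzyloxy)phenyl]-3-hydroxypropanoyl}oxazolidin-2-one, via Z-boron enolate 15 (not isolated), via boron aldolate 16 (not isolated)
Conditions: Bu2BOTf, Et3N, CH2Cl2, −78 → 0 °C; 14, −78 → 0 °C; pH 7 buffer, MeOH, 30 % H2O2, 0 °C
Reagents that add atoms: none
Why: Evans syn-glycolate aldol, in which the Z-boron enolate reacts through a Zimmerman–Traxler chair on the face left open by the (S)-benzyl group and sets the (3R) carbinol (later C2) and the (2S) ether carbon together.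

**Step 9**
Reactants: 17 syn-aldol imide
Product: 19 (2S,3R)-2-(benzyloxy)-3-[4-(benzyloxy)phenyl]-3-hydroxypropanoic acid, via peroxy acid 18 (not isolated)
Conditions: LiOH, H2O2, THF–H2O, 0 °C; Na2SO3; 1 M HCl
Reagents that add atoms: hydrogen peroxide, OO
Why: Lithium hydroperoxide attacks the exocyclic imide carbonyl selectively, and at 0 °C neither retro-aldol cleavage nor epimerisation should compete.

**Step 10**
Reactants: 5 8-bromo bottom unit; 9 2,4-bis(benzyloxy)-6-fluorobenzaldehyde
Product: 22 [2,4-bis(benzyloxy)-6-fluorophenyl](3,5,7,3',5'-penta-O-benzyl-4'-O-methylepigallocatechin-8-yl)methylium tetrafluoroborate, via 8-lithio flavan 20 (not isolated), via lithium diarylmethoxide 21 (not isolated)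
Conditions: n-BuLi, THF, −78 °C; 9, −78 → −40 °C; HBF4·OEt2 (2 equiv), Et2O, −78 → 0 °C; salt filtered off
Reagents that add atoms: tetrafluoroboric acid diethyl etherate, [H+].F[B-](F)(F)F.CCOCC
Why: Bromine–lithium exchange and 1,2-addition to the aldehyde are followed by acid ionisation of the diarylcarbinol to a carbenium ion stabilised by five ortho/para alkoxy donors, a known way to persistent diarylmethylium salts that also erases the carbinol stereocentre.

**Step 11**
Reactants: 22 fluoro diarylmethylium tetrafluoroborate; 19 (2S,3R)-hydroxy acid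
Product: 24 3,5,7,4'-tetra-O-benzylepiafzelechin-(4β→8)-3,5,7,3',5'-penta-O-benzyl-4'-O-methylepigallocatechin (new unit 2R,3R, 2,3-cis, 3,4-trans), via ether-tethered carbenium carboxylate 23 (not isolated)
Conditions: Cs2CO3 (2 equiv), 4CzIPN (2 mol %), 4 Å MS, MeCN–CH2Cl2 1:1 (0.01 M), Ar, 23 °C, dark 3 h, then 456 nm LED, 23 °C
Reagents that add atoms: none
Why: Proposed new method: in 22 the charge at C4 is shared with the ortho carbon C8a of the fluoro ring, so C8a–F behaves as a vinylogous acyl fluoride and the benzylic OH of 19, assisted by its own caesium carboxylate, should replace fluoride by addition–elimination (O1–C8a bond), whereas attack at C4 is reversible; this gives the better stabilised zwitterion 23. Light then moves one electron from the tethered α-benzyloxy carboxylate to the carbenium chromophore (directly or relayed by 4CzIPN), CO2 is lost and the nucleophilic C3 radical bonds to C4 (C3–C4 bond), so the step is redox-neutral overall. The closest known reaction types are SNAr of ortho and para leaving groups on alkoxy-substituted di- and triarylcarbenium dyes, the photochemical decarboxylative alkylation of acridinium ions at C9 by carboxylates, and the photoredox decarboxylative Giese addition to para-quinone methides. The pyran ring closes in the C–C event in the 6-endo-trig mode, at the exocyclic end of the quinoid C4=C4a bond. C2 comes unchanged from 19 and its equatorial aryl group fixes the half-chair; peri strain with the C5 benzyloxy group should push the bottom-unit aryl group at C4 into the pseudo-axial position (2,4-trans), and the benzyloxy group on the planar C3 radical should turn anti to it (3,4-trans and so 2,3-cis). The step needs substitution at C8a only and ring closure before any open-chain coupling: the first is secured by the single C–F bond (all other ortho and para carbons carry poorer alkoxide leaving groups), the second by high dilution and by switching the lamp on only after 23 has formed.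

**Step 12**
Reactants: 24 protected dimer
Product: 25 8-bromo (upper unit) derivative of 24
Conditions: NBS (1.0 equiv), CH2Cl2, −78 → 0 °C, dark
Reagents that add atoms: N-bromosuccinimide, O=C1CCC(=O)N1Br
Why: Electrophilic aromatic bromination, where C8 of the upper unit is the only free position not flanked by two benzyloxy groups (C6 of both units is), so it should react first.

**Step 13**
Reactants: 25 8-bromo dimer; 9 2,4-bis(benzyloxy)-6-fluorobenzaldehyde
Product: 28 [2,4-bis(benzyloxy)-6-fluorophenyl](protected dimer-8-yl)methylium tetrafluoroborate, via 8-lithio dimer 26 (not isolated), via lithium diarylmethoxide 27 (not isolated)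
Conditions: n-BuLi, THF, −78 °C; 9, −78 → −40 °C; HBF4·OEt2 (2 equiv), Et2O, −78 → 0 °C; salt filtered off
Reagents that add atoms: tetrafluoroboric acid diethyl etherate, [H+].F[B-](F)(F)F.CCOCC
Why: Same bromine–lithium exchange, 1,2-addition and carbinol ionisation as in step 10, where the carbinol is by far the most easily ionised site, so short cold contact with acid should spare the benzyl-protected interflavan bond.

**Step 14**
Reactants: 28 dimer-derived fluoro diarylmethylium tetrafluoroborate; 19 (2S,3R)-hydroxy acid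
Product: 30 tridecabenzyl ether of the target (top unit 2R,3R, 2,3-cis, 3,4-trans, 4β→8), via ether-tethered carbenium carboxylate 29 (not isolated)
Conditions: Cs2CO3 (2 equiv), 4CzIPN (2 mol %), 4 Å MS, MeCN–CH2Cl2 1:1 (0.01 M), Ar, 23 °C, dark 3 h, then 456 nm LED, 23 °C
Reagents that add atoms: none
Why: Proposed new method: as in step 11, the cation-activated C8a–F of the new ring A is displaced by the benzylic OH of 19, and photoinduced electron transfer, loss of CO2 and 6-endo-trig bonding of the C3 radical to C4 close the top C ring under the same control (equatorial C2 aryl, pseudo-axial C4 aryl, C3 benzyloxy anti to it); the closest known reaction types are SNAr on alkoxy-substituted carbenium dyes and photochemical decarboxylative alkylation of acridinium ions or para-quinone methides.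

**Step 15**
Reactants: 30 tridecabenzyl ether
Product: 31 epiafzelechin-(4β→8)-epiafzelechin-(4β→8)-4'-O-methylepigallocatechin (target)
Conditions: H2 (1 atm), Pd(OH)2/C, THF–MeOH–H2O, 23 °C
Reagents that add atoms: none
Why: Catalytic hydrogenolysis cleaves all aryl and alkyl benzyl ethers, while the methyl ether, the pyran C–O bonds and both interflavan bonds should survive, as is usual for benzylated proanthocyanidins, and no stereocentre is involved.

## Compound list

1 | (−)-epigallocatechin | Oc1c(O)cc([C@H]2Oc3c(c(O)cc(O)c3)C[C@H]2O)cc1O | starting material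
2 | 4'-O-methyl-(−)-epigallocatechin | COc1c(O)cc([C@H]2Oc3c(c(O)cc(O)c3)C[C@H]2O)cc1O | intermediate
3 | 5,7,3',5'-tetra-O-benzyl-4'-O-methyl-(−)-epigallocatechin | COc1c(OCc4ccccc4)cc([C@H]2Oc3c(c(OCc4ccccc4)cc(OCc4ccccc4)c3)C[C@H]2O)cc1OCc1ccccc1 | intermediate
4 | 3,5,7,3',5'-penta-O-benzyl-4'-O-methyl-(−)-epigallocatechin | COc1c(OCc4ccccc4)cc([C@H]2Oc3c(c(OCc4ccccc4)cc(OCc4ccccc4)c3)C[C@H]2OCc2ccccc2)cc1OCc1ccccc1 | intermediate
5 | 8-bromo derivative of 4 | COc1c(OCc4ccccc4)cc([C@H]2Oc3c(c(OCc4ccccc4)cc(OCc4ccccc4)c3Br)C[C@H]2OCc2ccccc2)cc1OCc1ccccc1 | intermediate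
6 | 5-fluororesorcinol | Oc1cc(O)cc(F)c1 | starting material
7 | 1,3-bis(benzyloxy)-5-fluorobenzene | Fc1cc(OCc2ccccc2)cc(OCc2ccccc2)c1 | intermediate
8 | [2,4-bis(benzyloxy)-6-fluorobenzylidene]dimethyliminium dichlorophosphate | C[N+](C)=Cc1c(F)cc(OCc2ccccc2)cc1OCc1ccccc1.[O-]P(=O)(Cl)Cl | intermediate
9 | 2,4-bis(benzyloxy)-6-fluorobenzaldehyde | O=Cc1c(F)cc(OCc2ccccc2)cc1OCc1ccccc1 | intermediate
10 | (S)-4-benzyloxazolidin-2-one | N1C(=O)OC[C@@H]1Cc1ccccc1 | starting material
11 | benzyloxyacetyl chloride | O=C(Cl)COCc1ccccc1 | starting material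
12 | N-lithio-(S)-4-benzyloxazolidin-2-one | [Li]N1C(=O)OC[C@@H]1Cc1ccccc1 | intermediate
13 | (S)-4-benzyl-3-(benzyloxyacetyl)oxazolidin-2-one | O=C(COCc1ccccc1)N1C(=O)OC[C@@H]1Cc1ccccc1 | intermediate
14 | 4-(benzyloxy)benzaldehyde | O=Cc1ccc(OCc2ccccc2)cc1 | starting material
15 | (Z)-dibutylboron enolate of 13 | CCCCB(CCCC)O/C(=C\OCc1ccccc1)N1C(=O)OC[C@@H]1Cc1ccccc1 | intermediate
16 | dibutylboron aldolate of 17 | O=C([C@@H](OCc1ccccc1)[C@H](OB(CCCC)CCCC)c1ccc(OCc2ccccc2)cc1)N1C(=O)OC[C@@H]1Cc1ccccc1 | intermediate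
17 | (S)-4-benzyl-3-{(2S,3R)-2-(benzyloxy)-3-[4-(benzyloxy)phenyl]-3-hydroxypropanoyl}oxazolidin-2-one | O=C([C@@H](OCc1ccccc1)[C@H](O)c1ccc(OCc2ccccc2)cc1)N1C(=O)OC[C@@H]1Cc1ccccc1 | intermediate
18 | (2S,3R)-2-(benzyloxy)-3-[4-(benzyloxy)phenyl]-3-hydroxypropaneperoxoic acid | OOC(=O)[C@@H](OCc1ccccc1)[C@H](O)c1ccc(OCc2ccccc2)cc1 | intermediate
19 | (2S,3R)-2-(benzyloxy)-3-[4-(benzyloxy)phenyl]-3-hydroxypropanoic acid | OC(=O)[C@@H](OCc1ccccc1)[C@H](O)c1ccc(OCc2ccccc2)cc1 | intermediate
20 | 8-lithio derivative of 4 | COc1c(OCc4ccccc4)cc([C@H]2Oc3c(c(OCc4ccccc4)cc(OCc4ccccc4)c3[Li])C[C@H]2OCc2ccccc2)cc1OCc1ccccc1 | intermediate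
21 | lithium [2,4-bis(benzyloxy)-6-fluorophenyl](bottom unit-8-yl)methoxide (carbinol carbon undefined) | COc1c(OCc4ccccc4)cc([C@H]2Oc3c(c(OCc4ccccc4)cc(OCc4ccccc4)c3C(O[Li])c3c(F)cc(OCc4ccccc4)cc3OCc3ccccc3)C[C@H]2OCc2ccccc2)cc1OCc1ccccc1 | intermediate
22 | [2,4-bis(benzyloxy)-6-fluorophenyl](bottom unit-8-yl)methylium tetrafluoroborate | COc1c(OCc4ccccc4)cc([C@H]2Oc3c(c(OCc4ccccc4)cc(OCc4ccccc4)c3[CH+]c3c(F)cc(OCc4ccccc4)cc3OCc3ccccc3)C[C@H]2OCc2ccccc2)cc1OCc1ccccc1.F[B-](F)(F)F | intermediate
23 | zwitterion: 22 with F replaced by the (1R,2S)-2-(benzyloxy)-1-[4-(benzyloxy)phenyl]-2-carboxylatoethoxy group | COc1c(OCc4ccccc4)cc([C@H]2Oc3c(c(OCc4ccccc4)cc(OCc4ccccc4)c3[CH+]c3c(O[C@H](c4ccc(OCc5ccccc5)cc4)[C@H](OCc4ccccc4)C(=O)[O-])cc(OCc4ccccc4)cc3OCc3ccccc3)C[C@H]2OCc2ccccc2)cc1OCc1ccccc1 | intermediate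
24 | 3,5,7,4'-tetra-O-benzylepiafzelechin-(4β→8)-3,5,7,3',5'-penta-O-benzyl-4'-O-methylepigallocatechin | COc1c(OCc4ccccc4)cc([C@H]2Oc3c(c(OCc4ccccc4)cc(OCc4ccccc4)c3[C@H]3c4c(OCc5ccccc5)cc(OCc5ccccc5)cc4O[C@H](c4ccc(OCc5ccccc5)cc4)[C@@H]3OCc3ccccc3)C[C@H]2OCc2ccccc2)cc1OCc1ccccc1 | intermediate
25 | 24 with Br at C8 of the upper unit | COc1c(OCc4ccccc4)cc([C@H]2Oc3c(c(OCc4ccccc4)cc(OCc4ccccc4)c3[C@H]3c4c(OCc5ccccc5)cc(OCc5ccccc5)c(Br)c4O[C@H](c4ccc(OCc5ccccc5)cc4)[C@@H]3OCc3ccccc3)C[C@H]2OCc2ccccc2)cc1OCc1ccccc1 | intermediate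
26 | 24 with Li at C8 of the upper unit | COc1c(OCc4ccccc4)cc([C@H]2Oc3c(c(OCc4ccccc4)cc(OCc4ccccc4)c3[C@H]3c4c(OCc5ccccc5)cc(OCc5ccccc5)c([Li])c4O[C@H](c4ccc(OCc5ccccc5)cc4)[C@@H]3OCc3ccccc3)C[C@H]2OCc2ccccc2)cc1OCc1ccccc1 | intermediate
27 | lithium [2,4-bis(benzyloxy)-6-fluorophenyl](dimer-8-yl)methoxide (carbinol carbon undefined) | COc1c(OCc4ccccc4)cc([C@H]2Oc3c(c(OCc4ccccc4)cc(OCc4ccccc4)c3[C@H]3c4c(OCc5ccccc5)cc(OCc5ccccc5)c(C(O[Li])c5c(F)cc(OCc6ccccc6)cc5OCc5ccccc5)c4O[C@H](c4ccc(OCc5ccccc5)cc4)[C@@H]3OCc3ccccc3)C[C@H]2OCc2ccccc2)cc1OCc1ccccc1 | intermediate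
28 | [2,4-bis(benzyloxy)-6-fluorophenyl](dimer-8-yl)methylium tetrafluoroborate | COc1c(OCc4ccccc4)cc([C@H]2Oc3c(c(OCc4ccccc4)cc(OCc4ccccc4)c3[C@H]3c4c(OCc5ccccc5)cc(OCc5ccccc5)c([CH+]c5c(F)cc(OCc6ccccc6)cc5OCc5ccccc5)c4O[C@H](c4ccc(OCc5ccccc5)cc4)[C@@H]3OCc3ccccc3)C[C@H]2OCc2ccccc2)cc1OCc1ccccc1.F[B-](F)(F)F | intermediate
29 | zwitterion: 28 with F replaced by the (1R,2S)-2-(benzyloxy)-1-[4-(benzyloxy)phenyl]-2-carboxylatoethoxy group | COc1c(OCc4ccccc4)cc([C@H]2Oc3c(c(OCc4ccccc4)cc(OCc4ccccc4)c3[C@H]3c4c(OCc5ccccc5)cc(OCc5ccccc5)c([CH+]c5c(O[C@H](c6ccc(OCc7ccccc7)cc6)[C@H](OCc6ccccc6)C(=O)[O-])cc(OCc6ccccc6)cc5OCc5ccccc5)c4O[C@H](c4ccc(OCc5ccccc5)cc4)[C@@H]3OCc3ccccc3)C[C@H]2OCc2ccccc2)cc1OCc1ccccc1 | intermediate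
30 | tridecabenzyl ether of the target | COc1c(OCc4ccccc4)cc([C@H]2Oc3c(c(OCc4ccccc4)cc(OCc4ccccc4)c3[C@H]3c4c(OCc5ccccc5)cc(OCc5ccccc5)c([C@H]5c6c(OCc7ccccc7)cc(OCc7ccccc7)cc6O[C@H](c6ccc(OCc7ccccc7)cc6)[C@@H]5OCc5ccccc5)c4O[C@H](c4ccc(OCc5ccccc5)cc4)[C@@H]3OCc3ccccc3)C[C@H]2OCc2ccccc2)cc1OCc1ccccc1 | intermediate
31 | epiafzelechin-(4β→8)-epiafzelechin-(4β→8)-4'-O-methylepigallocatechin | COc1c(O)cc([C@H]2Oc3c(c(O)cc(O)c3[C@H]3c4c(O)cc(O)c([C@H]5c6c(O)cc(O)cc6O[C@H](c6ccc(O)cc6)[C@@H]5O)c4O[C@H](c4ccc(O)cc4)[C@@H]3O)C[C@H]2O)cc1O | target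

## Step count and risks

Total step count: 15. Longest linear sequence: 10 (steps 1–4 and 10–15).

**Step 11 (labelled step).** Fluoride displacement may be slower than ion-pair collapse or light-driven coupling. The C–C bond would then form without the ether tether and without control at C4. Facial control in the ring closure may also be poor. The fallback uses known chemistry and a different bond set. It sets out from 4 and comes back at 24. Purchased (−)-epiafzelechin F1 is perbenzylated (NaH, BnBr, DMF) to 3,5,7,4'-tetra-O-benzylepiafzelechin F2. This is oxidised at C4 with DDQ in the presence of 2-ethoxyethanol to the 4β-(2-ethoxyethoxy) ether F3. F3 is then coupled with an excess of 4 under TMSOTf catalysis (CH2Cl2, −78 °C). Friedel–Crafts attack of C8 of 4 on the flavan-4-yl cation, anti to the 3-benzyloxy group, gives 24.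

**Step 14 (labelled step).** The processes that endanger step 11 apply here too. Crowding next to the middle unit may further slow both the fluoride displacement and the ring closure. The fallback uses known chemistry. It sets out from 24 and comes back at 30. The 4β-(2-ethoxyethoxy) ether F3 of the preceding fallback is condensed with 24 as the nucleophile (TMSOTf, CH2Cl2, −78 °C). This chain extension at C8 of the upper unit has the usual 3,4-trans outcome.

**Step 12.** Site selectivity may be poor between C8 and C6 of the upper unit and C6 of the bottom unit, and over-bromination is possible. The fallback fixes the halogen on the small building block. It sets out from 9 and 5 and comes back at 25. Aldehyde 9 is brominated (NBS, MeCN) to 4,6-bis(benzyloxy)-3-bromo-2-fluorobenzaldehyde F4, where isomers can be removed and the position checked. Lithio flavan 20, made from 5, is added and the carbinol ionised as in step 10. This gives the bromo-fluoro diarylmethylium tetrafluoroborate F5. Annulation of F5 with 19 under the conditions of step 11 delivers 25 directly.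

## Further compounds

F1 | step 11 | (−)-epiafzelechin | Oc1ccc([C@H]2Oc3c(c(O)cc(O)c3)C[C@H]2O)cc1
F2 | step 11 | 3,5,7,4'-tetra-O-benzyl-(−)-epiafzelechin | C(c1ccccc1)Oc1ccc([C@H]2Oc3c(c(OCc4ccccc4)cc(OCc4ccccc4)c3)C[C@H]2OCc2ccccc2)cc1
F3 | step 11 | 3,5,7,4'-tetra-O-benzyl-4β-(2-ethoxyethoxy)epiafzelechin | CCOCCO[C@H]1c2c(OCc3ccccc3)cc(OCc3ccccc3)cc2O[C@H](c2ccc(OCc3ccccc3)cc2)[C@@H]1OCc1ccccc1
F0 | step 14 | none | none
F4 | step 12 | 4,6-bis(benzyloxy)-3-bromo-2-fluorobenzaldehyde | O=Cc1c(F)c(Br)c(OCc2ccccc2)cc1OCc1ccccc1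
F5 | step 12 | [4,6-bis(benzyloxy)-3-bromo-2-fluorophenyl](bottom unit-8-yl)methylium tetrafluoroborate | COc1c(OCc4ccccc4)cc([C@H]2Oc3c(c(OCc4ccccc4)cc(OCc4ccccc4)c3[CH+]c3c(F)c(Br)c(OCc4ccccc4)cc3OCc3ccccc3)C[C@H]2OCc2ccccc2)cc1OCc1ccccc1.F[B-](F)(F)F
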